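Readings and results were generated by integration for substances that don't exist; the scatter is artificial.

in all of them: catalyst 1.5 mM
- teal: substrate 10 mM; reagent 18 mM; run made earlier
- red: substrate 6.7 mM; reagent 18 mM; run made earlier
- grey: substrate 15 mM; reagent 18 mM; run made earlier
- Monday's: substrate 10 mM (in portions, 5, over 2.0 h); reagent 18.0 mM; first portion at the start, last at 2.0 h; time 3.0 h
- Thursday's: substrate 10 mM; reagent 18.0 mM (fed, over 12 min); all else is in the flask from the start; the feed brings no volume worth counting; time 3.0 h
- Friday's: substrate 10 mM; reagent 18.0 mM; everything together at the start; time 3.0 h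
- Sunday's: substrate 10 mM (fed, over 2.0 h); reagent 18.0 mM; all else is in the flask from the start; the feed brings no volume worth counting; time 3.0 h
- Tuesday's: substrate 10 mM; reagent 18.0 mM (fed, over 2.0 h); all else is in the flask from the start; the feed brings no volume worth counting; time 3.0 h

- teal (time / h: target / %, uncatalysed product / %): 0.250: 3.5, 1.8; 0.417: 6.5, 3.8; 0.667: 8.8, 5.4; 1.00: 13.8, 7.9; 2.00: 22.8, 13.1; 3.00: 29.5, 16.7
- red (time / h: target / %, uncatalysed product / %): 0.167: 2.4, 1.3; 0.500: 6.8, 4.5; 0.833: 11.7, 6.6; 1.33: 16.6, 9.6; 2.00: 23.5, 13.2; 2.50: 26.9, 15.9
- grey (time / h: target / %, uncatalysed product / %): 0.167: 2.0, 1.3; 0.500: 6.5, 3.7; 0.833: 10.8, 6.4; 1.33: 16.0, 8.9; 2.00: 22.1, 12.3; 2.50: 24.9, 14.6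

(standard deviation of a reading: 0.3 percentage points)

- what was read earlier has a scatter of 0.3 percentage points, one standard deviation

- which flask leads in share of target in target plus uncatalysed product ("all alike" within 1.5 percentage points) (Monday's / Thursday's / Friday's / Sunday's / Tuesday's / all alike)
- share of target in target plus uncatalysed product at the end, Monday's
- share of target in target plus uncatalysed product at the end, Thursday's
- share of target in target plus uncatalysed product at the end, Friday's
- share of target in target plus uncatalysed product at the end, Sunday's
- share of target in target plus uncatalysed product at the end, Tuesday's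

The grey run held about twice the substrate of the red run, yet by 2.50 h it had converted 39.5% of its charge against 42.8% in the red run, so we take both routes as close to first order in substrate, and dosing substrate should then slow them together without moving their ratio.

That ratio is what we carry: the selectivity factor, meaning target formed over uncatalysed product formed, summed over the last readings of the three runs.

| run, last reading | target | uncatalysed product | ratio |
|---|---|---|---|
| teal | 29.5% | 16.7% | 1.77 |
| red | 26.9% | 15.9% | 1.69 |
| grey | 24.9% | 14.6% | 1.71 |

The sums give 1.72, so a target share of 63.3%, and this is the number we would commit to for each of the five flasks, which makes them all alike.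

The weak link is reagent: Thursday's and Tuesday's flasks begin without their full charge of it. If the target route had one reagent order more, its ratio would sink as reagent is used. Counting one reagent per substrate, mean reagent between the fourth and last readings stood at 0.866 of its earlier mean, averaged over the runs, so the ratio should have fallen to that fraction. Pooled, it went from 1.76 to 1.68, a fraction of 0.955, nearer to one than to that expected fraction. We hold the link, and note that reagent at the last reading of the grey run is reckoned at 12.1 mM.

The forecast gives 63.5%, 63.5%, 63.5%, 63.5% and 63.5% for Monday's, Thursday's, Friday's, Sunday's and Tuesday's, with the verdict all alike, a little above our share: “So both routes appear to have the same reagent order, and reagent feeding should not matter either.”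

Monday's gives 63.5%, Thursday's 63.5%, Friday's 63.5%, Sunday's 63.5% and Tuesday's 63.5%: all alike. Thursday's flask averaged 8.92 mM of reagent over its first 12 min, less than the amount reckoned for the last reading of the grey run, and its 16.7% of uncatalysed product at 3.00 h, times our factor, gives 28.7% of target against the 29.0% it holds.

    substrate + reagent → uncatalysed product (k = 5.00 M⁻¹ h⁻¹)
    substrate + reagent + catalyst → catalyst + target (k = 5800 M⁻² h⁻¹)

The catalysed route carries the catalyst as a factor, so a neighbour of Friday's flask with 0.38 mM of catalyst takes the factor 0.436 and a share of 30.4%, and that neighbour ends at 30.6%.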